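The ten-membered carbocycle (germacrane numbering C1–C10; C7 bears the isopropyl group) is made by contraction of an eleven-membered thiacycle in which sulfur bridges C1 and C10. A Ramberg–Bäcklund reaction expels that sulfur as SO2, joins C1 to C10 and creates the Z-C1=C10 alkene that later becomes the cis-1,10-epoxide. The step exploits that C1 and C10 are flanked only by the CH2 groups C2 and C9, so no β-leaving group interferes. Its precursor, a cyclic sulfone, already carries the E-C4=C5 alkene and the C6/C7/C8 triad, set by an Evans syn-aldol and an Evans–Tishchenko reduction; directed and Shi epoxidations finish the route.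

Key step: step 10

Remark: atom labels C1–C11 follow germacrane numbering throughout; the sulfur-bearing carbon C10 is carried as both epimers from 6 to 19 and is left undefined in their SMILES, because it becomes sp2 in step 10.

Step 1
Reactants: 1 5-chloropent-1-yne
Product: 3 (E)-5-chloro-1-iodo-2-methylpent-1-ene, via alkenylalane 2 (not isolated)
Conditions: Me3Al, Cp2ZrCl2 (cat.), CH2Cl2, 0 °C to rt; then I2, THF, −30 to 0 °C
Reagents that add atoms: trimethylaluminium C[Al](C)C; iodine II
Why: Negishi zirconium-catalysed carboalumination adds Me and Al syn across the alkyne with Me on the internal carbon, and iodinolysis with retention should fix the E geometry of the future C4=C5 bond.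

Step 2
Reactants: 4 (E)-but-2-enal (crotonaldehyde); 5 triphenylmethanethiol
Product: 6 3-(tritylsulfanyl)butanal (racemic)
Conditions: Et3N (cat.), CH2Cl2, 0 °C to rt
Reagents that add atoms: none
Why: Base-catalysed thia-Michael addition should place the protected sulfur on the future C10, whose configuration is irrelevant.

Step 3
Reactants: 7 (R)-4-benzyl-3-(3-methylbutanoyl)oxazolidin-2-one; 6 3-(tritylsulfanyl)butanal
Product: 9 (R)-4-benzyl-3-[(2R,3S)-3-hydroxy-2-(propan-2-yl)-5-(tritylsulfanyl)hexanoyl]oxazolidin-2-one, via boron enolate 8 (not isolated)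
Conditions: Bu2BOTf, i-Pr2NEt, CH2Cl2, −78 to 0 °C; then 6, −78 to 0 °C; MeOH/pH 7 buffer work-up without peroxide
Reagents that add atoms: none
Why: Evans syn-aldol reaction, in which the Z-boron enolate reacts through a Zimmerman–Traxler chair on the face away from the benzyl group, should set C7 and C8 (7,8-syn) under auxiliary control.

Step 4
Reactants: 9 aldol adduct
Product: 10 (2R,3S)-3-hydroxy-N-methoxy-N-methyl-2-(propan-2-yl)-5-(tritylsulfanyl)hexanamide
Conditions: MeNHOMe·HCl, AlMe3, CH2Cl2, −15 to 0 °C
Reagents that add atoms: N,O-dimethylhydroxylamine hydrochloride CNOC.Cl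
Why: Aluminium-amide transamination to the Weinreb amide, assisted by the free β-hydroxyl, should cleave the auxiliary at the exocyclic carbonyl without touching C7 or C8.

Step 5
Reactants: 3 (E)-5-chloro-1-iodo-2-methylpent-1-ene; 10 Weinreb amide
Product: 12 (4E,7R,8S)-1-chloro-8-hydroxy-4-methyl-7-(propan-2-yl)-10-(tritylsulfanyl)undec-4-en-6-one, via alkenyllithium 11 (not isolated)
Conditions: 3, t-BuLi (2 equiv), Et2O, −78 °C; added to 10 pretreated with i-PrMgCl (1 equiv), THF, −78 to −20 °C
Reagents that add atoms: none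
Why: Iodine–lithium exchange with retention of alkene geometry followed by Weinreb ketone synthesis (the chelated adduct prevents over-addition) should give the β-hydroxy enone, the alkyl chloride being inert at −78 °C.

Step 6
Reactants: 12 β-hydroxy enone
Product: 13 (4E,6S,7S,8S)-1-chloro-6-hydroxy-4-methyl-7-(propan-2-yl)-10-(tritylsulfanyl)undec-4-en-8-yl acetate
Conditions: SmI2 (0.3 equiv), MeCHO (excess), THF, −10 °C
Reagents that add atoms: acetaldehyde CC=O
Why: Evans–Tishchenko reduction, in which the samarium-bound hemiacetal on O8 delivers hydride intramolecularly to the C6 ketone through a chair transition state, should set C6 1,3-anti to C8 and leave O8 acetylated and O6 free.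

Step 7
Reactants: 13 hydroxy acetate
Product: 14 C6 triisopropylsilyl ether of 13
Conditions: TIPSOTf, 2,6-lutidine, CH2Cl2, 0 °C to rt
Reagents that add atoms: triisopropylsilyl triflate CC(C)[Si](C(C)C)(C(C)C)OS(=O)(=O)C(F)(F)F
Why: Silylation of the hindered allylic alcohol with a silyl triflate should protect O6 with a group that does not migrate to O8 under the later basic steps.

Step 8
Reactants: 14 silyl ether
Product: 16 (E)-5,11-dimethyl-8-(propan-2-yl)-7-[(triisopropylsilyl)oxy]-1-thiacycloundec-5-en-9-ol, via thiol 15 (not isolated)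
Conditions: (i) Et3SiH, TFA (5% v/v), CH2Cl2, 0 °C; (ii) K2CO3, NaI (cat.), degassed MeOH–THF, 2 mM, 50 °C
Reagents that add atoms: none
Why: Ionic detritylation followed by high-dilution intramolecular SN2 thioetherification (C10 thiolate on C1–Cl) should close the eleven-membered ring while the C8 acetate is methanolysed, with no stereocentre affected.

Step 9
Reactants: 16 cyclic sulfide
Product: 17 the 1,1-dioxide (cyclic sulfone) of 16
Conditions: (NH4)6Mo7O24·4H2O (cat.), 30% H2O2, EtOH, 0 °C to rt
Reagents that add atoms: hydrogen peroxide OO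
Why: Molybdate-catalysed oxidation of a sulfide to the sulfone should be much faster than epoxidation of the unactivated C4=C5 alkene.

Step 10
Reactants: 17 cyclic sulfone
Product: 20 (1(10)Z,4E)-6-O-triisopropylsilyl-germacra-1(10),4-diene-6,8-diol, via α-bromo sulfone 18 (not isolated), via episulfone 19 (not isolated)
Conditions: KOH/Al2O3, CBr2F2, t-BuOH–CH2Cl2, 5 °C to rt
Reagents that add atoms: none
Why: One-pot halogenative Ramberg–Bäcklund reaction: hydroxide deprotonates the sulfone at C1, the carbanion takes Br+ from CBr2F2 to give 18, a second deprotonation at C10 is followed by 1,3-displacement of bromide to the thiirane 1,1-dioxide 19, which loses SO2 cheletropically and stereospecifically. The closest known reaction type is the Ramberg–Bäcklund ring contraction of medium-ring and macrocyclic sulfones to cycloalkenes. The ten-membered carbocycle is closed in a 3-exo-tet mode (C10 carbanion on C1–Br) as the bicyclo[8.1.0] episulfone, and the eleven-membered ring contracts by the sulfur atom. No stereocentre is created: C10 becomes planar so both epimers converge, and C6, C7 and C8 are untouched. The step needs Z geometry at C1=C10, which should follow from the cis-fused episulfone (C2 and C9 on the same side of the three-membered ring, the less strained fusion and the usual kinetic outcome with hydroxide); CBr2F2 in place of CCl4 avoids dihalocarbene addition to C4=C5.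

Step 11
Reactants: 20 diene alcohol; 21 angelic acid [(Z)-2-methylbut-2-enoic acid]
Product: 22 8-O-angelate of 20
Conditions: 21, 2,4,6-trichlorobenzoyl chloride, Et3N, toluene, rt; then 20, 75 °C
Reagents that add atoms: none
Why: Yamaguchi-type mixed-anhydride acylation without DMAP should esterify the hindered C8 alcohol with retention at C8 and without Z-to-E isomerisation of the angelate.

Step 12
Reactants: 22 silyl ether angelate
Product: 23 (1(10)Z,4E)-8-angeloyloxygermacra-1(10),4-dien-6-ol
Conditions: HF·pyridine, pyridine–THF, rt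
Reagents that add atoms: none
Why: Buffered fluoride cleavage of the Si–O bond should free O6 without base-induced angelate isomerisation or acid-induced transannular cyclisation.

Step 13
Reactants: 23 allylic alcohol
Product: 24 (4S,5S)-4,5-epoxide of 23
Conditions: VO(acac)2 (5 mol%), t-BuOOH, CH2Cl2, 0 °C
Reagents that add atoms: tert-butyl hydroperoxide CC(C)(C)OO
Why: Hydroxyl-directed vanadium epoxidation reacts only at the allylic C4=C5 bond; A(1,3) strain with the C4 methyl holds C6–H in the alkene plane, so oxygen should be delivered to the face bearing O6 (threo), giving the 4S,5S trans-epoxide.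

Step 14
Reactants: 24 epoxy alcohol
Product: 25 6-acetate of 24
Conditions: Ac2O, pyridine, DMAP (cat.), CH2Cl2, 0 °C to rt
Reagents that add atoms: acetic anhydride CC(=O)OC(C)=O
Why: Standard O-acetylation should proceed with retention at C6.

Step 15
Reactants: 25 epoxy acetate
Product: 26 target, (1R,4S,5S,6R,7R,8S,10S)-6-acetoxy-1,10:4,5-diepoxygermacran-8-yl angelate
Conditions: D-fructose-derived Shi ketone (0.3 equiv), Oxone, K2CO3, Bu4NHSO4, MeCN–dimethoxymethane–aq. borate buffer (pH ≈ 10), 0 °C
Reagents that add atoms: potassium peroxymonosulfate (Oxone) [K+].[O-]S(=O)(=O)OO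
Why: Shi asymmetric epoxidation of the remaining trisubstituted alkene: in the spiro transition state the facial sense is fixed by the trans pair C10–Me/C2, as for the trans-alkenes that give (R,R)-epoxides with this ketone, which should give the 1R,10S cis-epoxide under reagent control while the electron-poor angelate is inert.

Compound list

1 | 5-chloropent-1-yne | C#CCCCCl | starting material
2 | (E)-(5-chloro-2-methylpent-1-en-1-yl)dimethylalane | ClCCC/C(C)=C/[Al](C)C | intermediate
3 | (E)-5-chloro-1-iodo-2-methylpent-1-ene | ClCCC/C(C)=C/I | intermediate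
4 | (E)-but-2-enal (crotonaldehyde) | C/C=C/C=O | starting material
5 | triphenylmethanethiol | SC(c1ccccc1)(c1ccccc1)c1ccccc1 | starting material
6 | 3-(tritylsulfanyl)butanal (racemic) | CC(CC=O)SC(c1ccccc1)(c1ccccc1)c1ccccc1 | intermediate
7 | (R)-4-benzyl-3-(3-methylbutanoyl)oxazolidin-2-one | CC(C)CC(=O)N1C(=O)OC[C@H]1Cc1ccccc1 | starting material
8 | (Z)-dibutylboron enolate of 7 | CC(C)/C=C(\OB(CCCC)CCCC)N1C(=O)OC[C@H]1Cc1ccccc1 | intermediate
9 | (R)-4-benzyl-3-[(2R,3S)-3-hydroxy-2-(propan-2-yl)-5-(tritylsulfanyl)hexanoyl]oxazolidin-2-one (both C5 epimers) | CC(SC(c1ccccc1)(c1ccccc1)c1ccccc1)C[C@H](O)[C@@H](C(C)C)C(=O)N1C(=O)OC[C@H]1Cc1ccccc1 | intermediate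
10 | (2R,3S)-3-hydroxy-N-methoxy-N-methyl-2-(propan-2-yl)-5-(tritylsulfanyl)hexanamide (both C5 epimers) | CC(SC(c1ccccc1)(c1ccccc1)c1ccccc1)C[C@H](O)[C@@H](C(C)C)C(=O)N(C)OC | intermediate
11 | (E)-(5-chloro-2-methylpent-1-en-1-yl)lithium | ClCCC/C(C)=C/[Li] | intermediate
12 | (4E,7R,8S)-1-chloro-8-hydroxy-4-methyl-7-(propan-2-yl)-10-(tritylsulfanyl)undec-4-en-6-one (both C10 epimers) | CC(SC(c1ccccc1)(c1ccccc1)c1ccccc1)C[C@H](O)[C@@H](C(C)C)C(=O)/C=C(\C)CCCCl | intermediate
13 | (4E,6S,7S,8S)-1-chloro-6-hydroxy-4-methyl-7-(propan-2-yl)-10-(tritylsulfanyl)undec-4-en-8-yl acetate (both C10 epimers) | CC(SC(c1ccccc1)(c1ccccc1)c1ccccc1)C[C@H](OC(C)=O)[C@@H](C(C)C)[C@@H](O)/C=C(\C)CCCCl | intermediate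
14 | C6 triisopropylsilyl ether of 13 | CC(SC(c1ccccc1)(c1ccccc1)c1ccccc1)C[C@H](OC(C)=O)[C@@H](C(C)C)[C@@H](O[Si](C(C)C)(C(C)C)C(C)C)/C=C(\C)CCCCl | intermediate
15 | free C10 thiol derived from 14 | CC(S)C[C@H](OC(C)=O)[C@@H](C(C)C)[C@@H](O[Si](C(C)C)(C(C)C)C(C)C)/C=C(\C)CCCCl | intermediate
16 | (E)-5,11-dimethyl-8-(propan-2-yl)-7-[(triisopropylsilyl)oxy]-1-thiacycloundec-5-en-9-ol (S bridges C1 and C10; C6, C7, C8 as in the target; both C10 epimers) | O[C@H]1CC(C)SCCC/C(C)=C/[C@H](O[Si](C(C)C)(C(C)C)C(C)C)[C@@H]1C(C)C | intermediate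
17 | 1,1-dioxide (cyclic sulfone) of 16 | O[C@H]1CC(C)S(=O)(=O)CCC/C(C)=C/[C@H](O[Si](C(C)C)(C(C)C)C(C)C)[C@@H]1C(C)C | intermediate
18 | C1-bromo derivative of sulfone 17 | O[C@H]1CC(C)S(=O)(=O)C(Br)CC/C(C)=C/[C@H](O[Si](C(C)C)(C(C)C)C(C)C)[C@@H]1C(C)C | intermediate
19 | cis-fused thiirane 1,1-dioxide across C1–C10 of the ten-membered ring | O[C@H]1CC2(C)C(CC/C(C)=C/[C@H](O[Si](C(C)C)(C(C)C)C(C)C)[C@@H]1C(C)C)S2(=O)=O | intermediate
20 | (1(10)Z,4E)-6-O-triisopropylsilyl-germacra-1(10),4-diene-6,8-diol | O[C@H]1C/C(C)=C\CC/C(C)=C/[C@H](O[Si](C(C)C)(C(C)C)C(C)C)[C@@H]1C(C)C | intermediate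
21 | angelic acid, (Z)-2-methylbut-2-enoic acid | C/C=C(/C)C(O)=O | starting material
22 | 8-O-angelate of 20 | C/C=C(/C)C(=O)O[C@H]1C/C(C)=C\CC/C(C)=C/[C@H](O[Si](C(C)C)(C(C)C)C(C)C)[C@@H]1C(C)C | intermediate
23 | (1(10)Z,4E)-8-angeloyloxygermacra-1(10),4-dien-6-ol | C/C=C(/C)C(=O)O[C@H]1C/C(C)=C\CC/C(C)=C/[C@H](O)[C@@H]1C(C)C | intermediate
24 | (4S,5S)-4,5-epoxide of 23 | C/C=C(/C)C(=O)O[C@H]1C/C(C)=C\CC[C@]2(C)O[C@H]2[C@H](O)[C@@H]1C(C)C | intermediate
25 | 6-acetate of 24 | C/C=C(/C)C(=O)O[C@H]1C/C(C)=C\CC[C@]2(C)O[C@H]2[C@H](OC(C)=O)[C@@H]1C(C)C | intermediate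
26 | (1R,4S,5S,6R,7R,8S,10S)-6-acetoxy-1,10:4,5-diepoxygermacran-8-yl angelate | C/C=C(/C)C(=O)O[C@H]1C[C@]2(C)O[C@@H]2CC[C@]2(C)O[C@H]2[C@H](OC(C)=O)[C@@H]1C(C)C | target

Total step count: 15. Longest linear sequence: 14 steps (steps 2 to 15; step 1 joins at step 5).

Steps most likely to fail

1. Step 10. The one-pot sequence may lose geometric control at C1=C10 (E/Z mixture), or brominate C1 twice and eliminate to a bromoalkene. The fallback sets out from 17 and separates halogenation from extrusion. LDA (2.2 equiv, THF, −78 °C) followed by hexachloroethane would place a single chlorine on C1 and give the isolated α-chloro sulfone F1. Aqueous KOH in dioxane (classical, kinetically cis-selective Ramberg–Bäcklund conditions) would then convert it into 20, where the route is rejoined.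

2. Step 8. Intermolecular S-alkylation (oligomers) may outrun the eleven-membered ring closure, and displacement of the chloride may be sluggish. The fallback sets out from 14 and closes the ring through a reversible S–S bond instead. KSAc/NaI in DMF would give the C1 thioacetate F2. Et3SiH/TFA and then K2CO3/MeOH would liberate the dithiol F3. Air oxidation at high dilution would close the twelve-membered cyclic disulfide F4, with thiol–disulfide exchange correcting oligomers. Tris(diethylamino)phosphine would then extrude one sulfur (thiolate attack at the primary C1) and return to 16.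

3. Step 15. Facial selectivity may be poor if the conformational bias of the ten-membered ring opposes the catalyst, and the acetate may hydrolyse slowly at pH 10. The fallback sets out from 25. NBS in THF–H2O would give the bromohydrin F5 by anti addition (Br at C1, tertiary OH at C10). DBU would close it to 26 with inversion at C1, so the oxygen ends on the face opposite to the one an electrophile prefers.

Further compounds

F1 | step 10 | C1-chloro derivative of sulfone 17 | O[C@H]1CC(C)S(=O)(=O)C(Cl)CC/C(C)=C/[C@H](O[Si](C(C)C)(C(C)C)C(C)C)[C@@H]1C(C)C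
F2 | step 8 | C1 thioacetate of 14 (chloride replaced by SAc) | CC(SC(c1ccccc1)(c1ccccc1)c1ccccc1)C[C@H](OC(C)=O)[C@@H](C(C)C)[C@@H](O[Si](C(C)C)(C(C)C)C(C)C)/C=C(\C)CCCSC(C)=O
F3 | step 8 | C1,C10-dithiol with free C8 hydroxyl | CC(S)C[C@H](O)[C@@H](C(C)C)[C@@H](O[Si](C(C)C)(C(C)C)C(C)C)/C=C(\C)CCCS
F4 | step 8 | twelve-membered cyclic disulfide (S–S between C1 and C10) | O[C@H]1CC(C)SSCCC/C(C)=C/[C@H](O[Si](C(C)C)(C(C)C)C(C)C)[C@@H]1C(C)C
F5 | step 15 | 1-bromo-10-hydroxy bromohydrin of 25 | C/C=C(/C)C(=O)O[C@H]1C[C@](C)(O)[C@@H](Br)CC[C@]2(C)O[C@H]2[C@H](OC(C)=O)[C@@H]1C(C)C
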